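## The problem

The target 14 is a 3,4-dihydroisocoumarin. An aromatic ring A is fused to a six-membered lactone ring B (C1 carbonyl, O2, C3, C4, C4a, C8a); C8 carries a free phenol and C3 carries a fifteen-carbon chain (C1' to C15') with a Z double bond at C6'=C7'. Closing ring B is easy, because a hydroxyl on C3 lactonises onto an ortho carboxyl group. The real tasks are the C4–C4a and C3–C1' bonds and the single stereocentre at C3, which is R. Nothing else in the molecule can relay stereochemistry, since the alkene lies six bonds from C3, so the configuration must come from a catalyst or be bought in a chiral building block. The Z alkene rules out hydrogenolysis and any radical, strongly acidic or isomerising conditions once it is in place. The lactone is opened by strong nucleophiles, and the C8 oxygen needs a protecting group that comes off without harming either. The enabling feature is that C3 is a carbinol carbon flanked by two methylenes: C4, bonded to the arene at C4a, and C1', the start of the chain. A vinylboron unit can therefore become C4–C3, taking an aryl electrophile at C4 and an alkyl nucleophile at C3, with the boron on C3 marking the future lactone oxygen.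

## Retrosynthesis

**14 to 13 (O–CH3 bond at C8).** The phenol is carried as its methyl ether 13 through all organometallic steps, where a free OH would quench the Grignard reagent and the boron ate complex. A benzyl ether would need hydrogenolysis, which the Z alkene forbids, and a silyl ether next to the ester would be at risk in alkaline peroxide. The methyl ether is already present in the commercial salicylate 1. Because it sits peri to the lactone carbonyl, BCl3 can remove it by chelation at low temperature. The forward step must cleave only this ether and leave the alkene and the lactone alone.

**13 to 12 to 11 (lactone C1–O2 bond; C3–O exchanged for C3–B).** Opening ring B gives the hydroxy ester 12, whose C3–O bond comes from the C3–B bond of the secondary pinacol boronate 11 by oxidation with retention. The lactone is closed late because the open methyl ester, shielded by two ortho substituents, tolerates the coupling conditions better than a lactone would. Compounds 11, 12 and 13 all carry the R descriptor at C3, and the spatial arrangement is the same throughout. The forward reactions must oxidise boron without touching the alkene and then close a six-membered ring onto a hindered ester.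

**11 to 2, 8 and 9 (C4–C4a and C3–C1' bonds, through ate complex 10).** Both skeletal bonds at the two-carbon bridge are cut at once. This leaves the aryl triflate 2, the Grignard reagent 8 and vinylboronic acid pinacol ester 9, which combine through the boron ate complex 10. Neighbouring cuts are weaker for this target:
- Opening a chiral terminal epoxide with an aryl-metal requires the stereocentre to be bought and is incompatible with the ester.
- Lateral lithiation of a toluate and addition to an aldehyde gives a racemate.
- Asymmetric reduction of the benzyl alkyl ketone must distinguish two methylene flanks.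

The three-component cut distinguishes the flanks by construction, since the aryl group goes to the terminal carbon and the alkyl group to the boron-bearing carbon. All three precursors are achiral and have no ring B. The forward reaction must deliver high enantioselectivity from the ligand and tolerate the ortho ester and the remote alkene.

**2 to 1 (aryl O–S bond).** The triflate 2 comes from commercial methyl 2-hydroxy-6-methoxybenzoate 1 by O-sulfonylation. The ortho ester makes the triflate electron-poor and therefore reactive in oxidative addition.

**8 to 7 to 6 to 3 and 4 (C–Mg bond; C6'=C7' geometry; C5'–C6' bond, through acetylide 5).** The Grignard reagent 8 comes from the chloride 7 by magnesium insertion. The Z alkene of 7 comes from the alkyne 6 by syn semihydrogenation. The alkyne 6 comes from dec-1-yne 3, through its lithium acetylide 5, and 1-bromo-5-chloropentane 4. The bromide must react and the chloride must survive as the handle for the organometallic. Both starting materials are commodity chemicals, and the geometry is set by a reaction whose Z selectivity is inherent.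

## Roads not taken

Alternative 1: The cut is at C4–C4a and C1–C8a, both bonds from ring B to the arene. The lithium enolate of the R β-lactone A2 would add to the aryne released from the silyl triflate A3, the resulting aryl anion would attack the lactone carbonyl, and fragmentation of the strained adduct would expand the four-membered lactone to ring B. The product is the methyl ether A1, which is the same compound as 13.
- Merits: two ring bonds form in one step and the heterocycle arrives complete. The C3–O bond is never touched, so the configuration of A2 is carried over unchanged. The regiochemistry is inherent, because the nucleophile adds meta to the methoxy group and places it at C8.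
- Weak points: insertion of arynes into C–C bonds is established for stabilised enolates such as β-keto esters, not for a bare β-lactone enolate. Such enolates undergo β-elimination with ring opening well below the temperatures at which fluoride releases the aryne. Simple α-arylation after proton transfer is a likely competitor. The stereocentre must be made beforehand in a separate enantioselective synthesis of A2.
- Comparison: this road would be shorter to A1 and more convergent in ring construction, and it shares the final demethylation with the chosen plan. The chosen plan sets against this a stereo-defining step of a known reaction type that uses only achiral pieces and forms no fragile intermediate.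

Alternative 2: The cut is in ring A at C6–C7 and C4a–C8a. Under TiCl4 the bis-silyl dienolate A6 would condense with the keto acetal A5, with terminal carbon to acetal carbon and central carbon to ketone carbon. Loss of methanol and water would aromatise ring A and give the salicylate A4.
- Merits: the phenol arrives free and the ester is already in place. Desilylation and lactonisation finish the synthesis, and no ether cleavage with a boron halide is needed next to the Z alkene. In this respect it is better than the chosen plan.
- Weak points: a benzene ring that can be bought is built from scratch. A5 is a β-silyloxy ketone, which under TiCl4 is prone to β-elimination and silyl loss. The C3 stereocentre is not set by the key step and needs its own asymmetric aldol or reduction inside a longer linear sequence.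
- Comparison: the chosen plan pays one deprotection step. In return it has a much shorter sequence in which the key step itself creates the stereocentre, and its ether cleavage is chelation-directed and runs at low temperature.

Alternative 3: The cut is at O2–C1 and O2–C3. A Baeyer–Villiger monooxygenase with O2 and NADPH would insert oxygen between the carbonyl carbon and the chain-bearing carbon of the racemising indanone A8. This expands the five-membered ketone ring to ring B and gives the mesylate A7.
- Merits: both C–O bonds of ring B and the stereocentre come from a racemate in one aerobic step. Full conversion to one enantiomer is possible in principle because the α-carbon epimerises. The reaction type is known for 2-alkylindanones with short chains.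
- Weak points: the fifteen-carbon chain makes A8 nearly insoluble in buffer and must fit the enzyme pocket. The enzyme must enforce migration of the secondary alkyl carbon over the aryl carbon, next to a peri sulfonate. Which enantiomer is delivered cannot be predicted. Racemisation must outrun oxidation. Removing the mesylate needs nucleophilic conditions that open the lactone. A8 itself takes several steps.
- Comparison: with a suitable enzyme this would be the most economical way to set C3 and would avoid the precious metal. The chosen plan sets against this a small-molecule catalyst with predictable scope, namely primary alkyl migrating groups and aryl triflates, and either product enantiomer is available by choosing the ligand antipode.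

Key step: step 5

## Route

Assumption: the sense of induction of the MandyPhos ligand is taken by analogy with simple aryl triflates. The antipode written as (Rp,Rp) is the one expected to give the R boronate 11; if the sense proves opposite, its mirror image is used with no other change.

Step 1
Reactants: 1 methyl 2-hydroxy-6-methoxybenzoate
Product: 2 methyl 2-methoxy-6-(trifluoromethylsulfonyloxy)benzoate
Conditions: Tf2O, pyridine, CH2Cl2, 0 °C → rt
Reagents that add atoms: trifluoromethanesulfonic anhydride, O=S(=O)(OS(=O)(=O)C(F)(F)F)C(F)(F)F
Why: O-sulfonylation of a phenol to the aryl triflate; the phenol is the only nucleophilic site and pyridine takes up the triflic acid, so the ester and methyl ether are untouched.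

Step 2
Reactants: 3 dec-1-yne; 4 1-bromo-5-chloropentane
Product: 6 1-chloropentadec-6-yne, via dec-1-ynyllithium 5 (not isolated)
Conditions: n-BuLi, THF, −78 → 0 °C; then 4, DMPU, −78 °C → rt
Reagents that add atoms: none
Why: Deprotonation of the terminal alkyne and SN2 alkylation of the lithium acetylide; bromide is displaced far faster than chloride, so the primary chloride survives as the handle for the later organometallic, and DMPU accelerates the substitution.

Step 3
Reactants: 6 1-chloropentadec-6-yne
Product: 7 (Z)-1-chloropentadec-6-ene
Conditions: H2 (1 atm), Pd/CaCO3 poisoned with Pb(OAc)2, quinoline, hexane, rt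
Reagents that add atoms: none
Why: Lindlar semihydrogenation; both hydrogens are delivered to the same face of the alkyne on the poisoned palladium surface, which gives the Z alkene, quinoline holds back over-reduction, and the primary chloride is not hydrogenolysed.

Step 4
Reactants: 7 (Z)-1-chloropentadec-6-ene
Product: 8 (Z)-pentadec-6-enylmagnesium chloride (THF solution, titrated and used directly)
Conditions: Mg turnings, I2 (cat.), THF, reflux
Reagents that add atoms: magnesium, [Mg]
Why: Grignard formation by insertion of magnesium into a primary alkyl chloride; the transient radical is of the 6-heptenyl type and cyclises too slowly to compete with capture at the metal, and the isolated Z alkene is inert to the reagent.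

Step 5
Reactants: 9 vinylboronic acid pinacol ester (2-ethenyl-4,4,5,5-tetramethyl-1,3,2-dioxaborolane); 8 (Z)-pentadec-6-enylmagnesium chloride; 2 methyl 2-methoxy-6-(trifluoromethylsulfonyloxy)benzoate
Product: 11 methyl 2-methoxy-6-[(2R,8Z)-2-(4,4,5,5-tetramethyl-1,3,2-dioxaborolan-2-yl)heptadec-8-enyl]benzoate, via chloromagnesium vinylboronate complex 10 (not isolated)
Conditions: 9 (slight excess over 8), THF, 0 °C → rt; then NaOTf, 2, Pd(OAc)2 (cat.), (Rp,Rp)-MandyPhos (cat.), THF/DMSO, 40 °C
Reagents that add atoms: none
Why: Addition of 8 to the vacant boron orbital of 9 gives the four-coordinate boronate 10, and the slight excess of 9 leaves no free Grignard reagent. Zerovalent palladium, formed in the flask from Pd(OAc)2 and the bisphosphine, inserts into the C–O bond of triflate 2 to give a cationic arylpalladium species (divalent palladium) whose open site binds the vinyl group of 10. This π-activation triggers the 1,2-shift of the primary alkyl group from boron to the α-carbon, anti to the metal (C3–C1'), and reductive elimination then joins the aryl group to the β-carbon (C4–C4a); no ring is closed. The closest known reaction type is the palladium-catalysed enantioselective conjunctive cross-coupling of Grignard-derived vinylboron ate complexes with aryl triflates in the presence of NaOTf. The C3 stereocentre is set under catalyst control: the chiral MandyPhos–palladium fragment selects the face of the vinyl group that it binds, and because the migration is strictly anti this fixes the R configuration at the boron-bearing carbon. The step needs the metallate shift to outrun direct transfer of the vinyl group (Suzuki–Miyaura product) and β-hydride elimination, which the wide-bite-angle ligand, the non-coordinating triflate counter-ion and NaOTf as chloride scavenger secure. Chemoselectivity rests on the substrate: the ester of 2 lies between two ortho substituents and is not attacked by the ate complex, the migrating group is a plain primary alkyl, and the remote dialkyl Z alkene does not compete for the metal.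

Step 6
Reactants: 11 methyl 2-methoxy-6-[(2R,8Z)-2-(4,4,5,5-tetramethyl-1,3,2-dioxaborolan-2-yl)heptadec-8-enyl]benzoate
Product: 13 (R)-8-methoxy-3-[(Z)-pentadec-6-enyl]isochroman-1-one, via hydroxy ester 12 (not isolated)
Conditions: 3 M NaOH, 30% H2O2, THF, 0 °C → rt; then TsOH·H2O (cat.), toluene, 60 °C
Reagents that add atoms: hydrogen peroxide, OO
Why: Oxidation of the secondary C–B bond (hydroperoxide adds to boron and the alkyl group migrates to oxygen with retention) gives the R alcohol 12, whose hydroxyl then closes the six-membered lactone onto the ortho ester; acid catalysis completes the lactonisation and re-closes any hydroxy acid formed by the base. The C3–O bond is not involved in the ring closure, so the configuration is kept.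

Step 7
Reactants: 13 (R)-8-methoxy-3-[(Z)-pentadec-6-enyl]isochroman-1-one
Product: 14 (R)-8-hydroxy-3-[(Z)-pentadec-6-enyl]isochroman-1-one (CNP0138671.1)
Conditions: BCl3, CH2Cl2, −78 → 0 °C; then H2O, 0 °C
Reagents that add atoms: none
Why: Chelation-assisted Lewis-acid O-demethylation; BCl3 bridges the lactone carbonyl and the peri methoxy oxygen, so chloride attacks only that methyl group at low temperature, while the isolated Z alkene, the secondary lactone C–O bond and the C3 stereocentre are left untouched.

## Compound list

1 | methyl 2-hydroxy-6-methoxybenzoate | COC(=O)c1c(O)cccc1OC | starting material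
2 | methyl 2-methoxy-6-(trifluoromethylsulfonyloxy)benzoate | COC(=O)c1c(OC)cccc1OS(=O)(=O)C(F)(F)F | intermediate
3 | dec-1-yne | C#CCCCCCCCC | starting material
4 | 1-bromo-5-chloropentane | ClCCCCCBr | starting material
5 | dec-1-ynyllithium | [Li]C#CCCCCCCCC | intermediate (not isolated)
6 | 1-chloropentadec-6-yne | ClCCCCCC#CCCCCCCCC | intermediate
7 | (Z)-1-chloropentadec-6-ene | ClCCCCC/C=C\CCCCCCCC | intermediate
8 | (Z)-pentadec-6-enylmagnesium chloride | CCCCCCCC/C=C\CCCCC[Mg]Cl | intermediate
9 | vinylboronic acid pinacol ester | C=CB1OC(C)(C)C(C)(C)O1 | starting material
10 | chloromagnesium [(Z)-pentadec-6-enyl](vinyl)(pinacolato)borate | C=C[B-]1(CCCCC/C=C\CCCCCCCC)OC(C)(C)C(C)(C)O1.[Mg+]Cl | intermediate (not isolated)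
11 | methyl 2-methoxy-6-[(2R,8Z)-2-(4,4,5,5-tetramethyl-1,3,2-dioxaborolan-2-yl)heptadec-8-enyl]benzoate | CCCCCCCC/C=C\CCCCC[C@@H](B1OC(C)(C)C(C)(C)O1)Cc1cccc(OC)c1C(=O)OC | intermediate
12 | methyl 2-[(2R,8Z)-2-hydroxyheptadec-8-enyl]-6-methoxybenzoate | CCCCCCCC/C=C\CCCCC[C@@H](O)Cc1cccc(OC)c1C(=O)OC | intermediate (not isolated)
13 | (R)-8-methoxy-3-[(Z)-pentadec-6-enyl]isochroman-1-one | CCCCCCCC/C=C\CCCCC[C@@H]1Cc2cccc(OC)c2C(=O)O1 | intermediate
14 | (R)-8-hydroxy-3-[(Z)-pentadec-6-enyl]isochroman-1-one | CCCCCCCC/C=C\CCCCC[C@@H]1Cc2cccc(O)c2C(=O)O1 | target

## Step count and risks

Total step count: 7. Longest linear sequence: 6 steps (steps 2 to 7, from dec-1-yne 3); step 1 is a one-step branch that joins at step 5.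

**Step 5 (key step).** The ortho ester carbonyl may chelate the cationic arylpalladium centre and compete with binding of the vinyl boronate. That would slow the metallate shift and let direct vinyl transfer or reduction of the triflate take over. The ortho substituent may also erode the facial selectivity, and any free Grignard reagent would attack the ester. Fallback, setting out from 7 and 2 and returning at 11: the boron is placed on C3 by enantioselective borylcupration of a styrene instead of by the metallate shift.
- Chloride 7 is displaced by lithium acetylide–ethylenediamine complex in DMSO to give (Z)-heptadec-8-en-1-yne F1.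
- Hydroboration of the terminal alkyne with pinacolborane and catalytic Cp2Zr(H)Cl gives 2-[(1E,8Z)-heptadeca-1,8-dienyl]-4,4,5,5-tetramethyl-1,3,2-dioxaborolane F2.
- Suzuki–Miyaura coupling of F2 with 2 (Pd(PPh3)4, K3PO4, aqueous dioxane) gives methyl 2-[(1E,8Z)-heptadeca-1,8-dienyl]-6-methoxybenzoate F3.
- Copper-catalysed enantioselective protoboration of the styrene double bond (CuCl, NaOt-Bu, a chiral bisphosphine, B2pin2, MeOH, THF) puts copper on the benzylic carbon C4 and boron on C3, and protonation gives 11. The remote dialkyl alkene does not react.

**Step 7.** During ether cleavage or on quenching, the Lewis acid and the HCl released may isomerise or hydrochlorinate the Z alkene, or the cleavage may stall at the boron chelate. Fallback, setting out from 8 and 9 and returning at 14: phenol and carboxyl are carried together as an acetonide, so no ether cleavage is needed.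
- Commercial 5-hydroxy-2,2-dimethyl-4H-1,3-benzodioxin-4-one F4 is converted (Tf2O, pyridine) into 2,2-dimethyl-4-oxo-4H-1,3-benzodioxin-5-yl trifluoromethanesulfonate F5.
- Conjunctive coupling of F5 with 8 and 9 under the conditions of step 5 gives 2,2-dimethyl-5-[(2R,8Z)-2-(4,4,5,5-tetramethyl-1,3,2-dioxaborolan-2-yl)heptadec-8-enyl]-4H-1,3-benzodioxin-4-one F6.
- Mild oxidation (NaBO3·4H2O, aqueous THF) gives 5-[(2R,8Z)-2-hydroxyheptadec-8-enyl]-2,2-dimethyl-4H-1,3-benzodioxin-4-one F7.
- NaH in THF at 0 °C makes the alkoxide attack the dioxinone carbonyl; the lactone closes, acetone is released and 14 is obtained directly.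

**Step 4.** Insertion into the primary chloride may start sluggishly and then be accompanied by Wurtz-type homocoupling. This gives a solution of uncertain titre and halide content, which would upset the stoichiometry of the ate complex. Fallback, setting out from 7 and returning at 11: the nucleophile is made by halogen–lithium exchange instead of metal insertion.
- Halide exchange (NaI, acetone, reflux) gives (Z)-1-iodopentadec-6-ene F8.
- t-BuLi (two equivalents, pentane/Et2O, −78 °C) gives (Z)-pentadec-6-enyllithium F9.
- Addition to 9 gives lithium [(Z)-pentadec-6-enyl](vinyl)(pinacolato)borate F10.
- Coupling of F10 with 2 under Pd(OAc)2 and the MandyPhos ligand in THF, without NaOTf, gives 11.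

**Step 6.** Ring closure onto the doubly ortho-substituted ester may be incomplete, and partial saponification in the alkaline oxidation may leave a mixture of open and closed forms. Fallback, setting out from 11 and returning at 13: the lactone is closed by carboxyl activation instead of transesterification. After the oxidation, the crude material is saponified on purpose (LiOH, aqueous THF/MeOH, 50 °C, then acidification) to 2-[(2R,8Z)-2-hydroxyheptadec-8-enyl]-6-methoxybenzoic acid F11. Carbodiimide activation of the acid (EDC·HCl, DMAP, CH2Cl2) then closes the ring to 13 with the C3–O bond untouched.

## Further compounds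

F1 | step 5 | (Z)-heptadec-8-en-1-yne | C#CCCCCC/C=C\CCCCCCCC
F2 | step 5 | 2-[(1E,8Z)-heptadeca-1,8-dienyl]-4,4,5,5-tetramethyl-1,3,2-dioxaborolane | CCCCCCCC/C=C\CCCCC/C=C/B1OC(C)(C)C(C)(C)O1
F3 | step 5 | methyl 2-[(1E,8Z)-heptadeca-1,8-dienyl]-6-methoxybenzoate | CCCCCCCC/C=C\CCCCC/C=C/c1cccc(OC)c1C(=O)OC
F4 | step 7 | 5-hydroxy-2,2-dimethyl-4H-1,3-benzodioxin-4-one | CC1(C)OC(=O)c2c(O)cccc2O1
F5 | step 7 | 2,2-dimethyl-4-oxo-4H-1,3-benzodioxin-5-yl trifluoromethanesulfonate | CC1(C)OC(=O)c2c(OS(=O)(=O)C(F)(F)F)cccc2O1
F6 | step 7 | 2,2-dimethyl-5-[(2R,8Z)-2-(4,4,5,5-tetramethyl-1,3,2-dioxaborolan-2-yl)heptadec-8-enyl]-4H-1,3-benzodioxin-4-one | CCCCCCCC/C=C\CCCCC[C@@H](B1OC(C)(C)C(C)(C)O1)Cc1cccc2OC(C)(C)OC(=O)c12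
F7 | step 7 | 5-[(2R,8Z)-2-hydroxyheptadec-8-enyl]-2,2-dimethyl-4H-1,3-benzodioxin-4-one | CCCCCCCC/C=C\CCCCC[C@@H](O)Cc1cccc2OC(C)(C)OC(=O)c12
F8 | step 4 | (Z)-1-iodopentadec-6-ene | ICCCCC/C=C\CCCCCCCC
F9 | step 4 | (Z)-pentadec-6-enyllithium | [Li]CCCCC/C=C\CCCCCCCC
F10 | step 4 | lithium [(Z)-pentadec-6-enyl](vinyl)(pinacolato)borate | C=C[B-]1(CCCCC/C=C\CCCCCCCC)OC(C)(C)C(C)(C)O1.[Li+]
F11 | step 6 | 2-[(2R,8Z)-2-hydroxyheptadec-8-enyl]-6-methoxybenzoic acid | CCCCCCCC/C=C\CCCCC[C@@H](O)Cc1cccc(OC)c1C(=O)O
A1 | alternative 1 | (R)-8-methoxy-3-[(Z)-pentadec-6-enyl]isochroman-1-one | CCCCCCCC/C=C\CCCCC[C@@H]1Cc2cccc(OC)c2C(=O)O1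
A2 | alternative 1 | (R)-4-[(Z)-pentadec-6-enyl]oxetan-2-one | CCCCCCCC/C=C\CCCCC[C@@H]1CC(=O)O1
A3 | alternative 1 | 3-methoxy-2-(trimethylsilyl)phenyl trifluoromethanesulfonate | COc1cccc(OS(=O)(=O)C(F)(F)F)c1[Si](C)(C)C
A4 | alternative 2 | methyl 2-hydroxy-6-[(2R,8Z)-2-(tert-butyldimethylsilyloxy)heptadec-8-enyl]benzoate | CCCCCCCC/C=C\CCCCC[C@@H](O[Si](C)(C)C(C)(C)C)Cc1cccc(O)c1C(=O)OC
A5 | alternative 2 | (5R,11Z)-5-(tert-butyldimethylsilyloxy)-1,1-dimethoxyicos-11-en-3-one | CCCCCCCC/C=C\CCCCC[C@@H](O[Si](C)(C)C(C)(C)C)CC(=O)CC(OC)OC
A6 | alternative 2 | 1-methoxy-1,3-bis(trimethylsilyloxy)buta-1,3-diene | COC(O[Si](C)(C)C)=CC(=C)O[Si](C)(C)C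
A7 | alternative 3 | (R)-8-(methanesulfonyloxy)-3-[(Z)-pentadec-6-enyl]isochroman-1-one | CCCCCCCC/C=C\CCCCC[C@@H]1Cc2cccc(OS(C)(=O)=O)c2C(=O)O1
A8 | alternative 3 | racemic 7-(methanesulfonyloxy)-2-[(Z)-pentadec-6-enyl]indan-1-one | CCCCCCCC/C=C\CCCCCC1Cc2cccc(OS(C)(=O)=O)c2C1=O
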